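The runs are simulated on assumed constants; scatter was added.

If target in the flask were to stand highest at the limit of 25 min, it would have to be still rising by then, so I first asked what stopped the fall of starting material in the earlier runs.

| flask | starting material | coupling partner | precatalyst | remark | time |
|---|---|---|---|---|---|
| blue | 2 M | 0.80 M | 10 mM | run made earlier |  |
| ochre | 2 M | 1.2 M | 10 mM | run made earlier |  |
| flask | 2.0 M | 1.60 M | 10 mM |  | 25 min |

| run | time / min | target / % | starting material / % |
|---|---|---|---|
| blue | 1.33 | 9.6 | 80.7 |
| blue | 2.00 | 16.9 | 79.3 |
| blue | 4.00 | 17.9 | 71.7 |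
| blue | 6.00 | 19.1 | 69.8 |
| blue | 10.0 | 17.7 | 66.3 |
| blue | 20.0 | 16.7 | 66.4 |
| blue | 30.0 | 16.6 | 67.3 |
| ochre | 1.33 | 17.4 | 73.5 |
| ochre | 2.00 | 21.7 | 68.3 |
| ochre | 4.00 | 27.4 | 60.0 |
| ochre | 6.00 | 26.7 | 55.5 |
| ochre | 10.0 | 26.2 | 52.1 |
| ochre | 20.0 | 24.4 | 51.6 |
| ochre | 30.0 | 24.1 | 52.2 |

(standard deviation of a reading: 1 percentage point)



* time up to 25 min at which target stands highest
* the amount of target, in percent of the starting material charged, at that time

In the blue and ochre runs the last three readings of starting material hardly moved, so I replaced each tail by its mean, 66.7% and 52.0%, with an error of 0.58 percentage points. Coupling partner had not run out: taken one to one, the blue run still held 0.133 M. So I formed the starting material consumed over the product of c(starting material) and c(coupling partner) left. This gave 3.75 M⁻¹ for blue and 3.86 M⁻¹ for ochre. I read that repeat as a balance and took the mean, 3.81 M⁻¹, as the stall quotient, an apparent equilibrium constant.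

Solved for the flask, it gave 1.20 M of starting material consumed. Starting material in both runs was level by 10.0 min, well short of the limit, so I expected a peak in the flask before the limit. Peak target read 0.572 of the plateau consumption, at 4.00 min to 6.00 min, which gave me 34.4%. The forecast said 33.5% at 4.5 min; where I read a balance, it read the stall as suggesting that "the catalyst dies rather than partner running out".

The flask gave 32.7% of target at 4.86 min.

    starting material + coupling partner ⇌ target (K = 1.90 M⁻¹, k = 0.188 M⁻¹ min⁻¹)
    starting material + coupling partner ⇌ isomer of the product (K = 1.93 M⁻¹, k = 0.0722 M⁻¹ min⁻¹)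
    target + catalyst ⇌ isomer of the product + catalyst, rate k3*[catalyst]*[target] forward; the back reaction follows from the equilibrium constant (k = 71.1 M⁻¹ min⁻¹)
    coupling partner + precatalyst → catalyst + spent reagent (k = 0.0424 M⁻¹ min⁻¹)

At 25.0 min the flask's starting material stood at 39.9% and its coupling partner at 24.6% of its charge, a stall quotient of 3.83 M⁻¹. At the start, by forward rates alone, the flask used starting material 2.6 times faster for target than for isomer of the product, while the two equilibrium constants times the starting c(starting material) stood at 3.8 and 3.9, kinetic against thermodynamic control. By 25.0 min the flask held 29.8% of target and 30.3% of isomer of the product. With 0.64 M of coupling partner, the stall quotient left 72.9% of the starting material, and that neighbouring flask kept 73% at 25.0 min.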